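**Plan** (germacranolide numbering: C1 ketone, C3 carbinol, C4=C5, C6–O lactone, C7, C8 angelate, C9 acetate, C10 carbinol, C11/C12/C13 lactone carbons)
1. Cuts, in retrosynthetic order: C2–C3 (ring-closing aldol-type bond); the C9 acetate and C8 angelate; the lactone bonds O–C6 and C7–C11 together, back to a (4Z,6E)-diene and 2-bromoacrylic acid; C5–C6 (Suzuki–Miyaura); C6=C7; O9/O10 (dihydroxylation); C9=C10 (olefination); C1–C2.
2. Enabling feature: the lactone oxygen sits on C6, which is allylic to the ring alkene C4=C5, and the lactone α-carbon C11 sits on the neighbouring C7. The five-membered ring O–C6–C7–C11–C12 can therefore be laid across the C6=C7 end of a C4=C5–C6=C7 diene: C7 takes the carbon, and the resulting C4–C5–C6 π-allyl takes the carboxylate oxygen at C6.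
3. Forward order: the chain C7–C10–C1–C2 is built from (S)-glyceraldehyde acetonide, the Z-alkene piece C3–C5 from propargyl alcohol, and the two are joined at C5–C6. The lactone ring is made first (step 14), the ten-membered carbocycle last (step 21).
4. Stereochemistry: C8 from the chiral pool; C9 and C10 by syn-dihydroxylation of a Z-enoate anti to the C8–O bond; C7 and C6 in the key step (1,2-induction from C8, syn delivery of carbon and oxygen across the E-alkene to give the trans-lactone); 4Z from an anti-carbomagnesiation; C3 in the ring closure.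
5. C1/C2 are carried as a silylated chlorohydrin. This keeps C1 from forming a hemiketal or lactone with O8 while O8 is esterified, and later supplies the enolate for the ring closure.

Key step: step 14

Assumption: the C1 carbinol centre made in step 5 is carried as a mixture of epimers (its SMILES carry no descriptor at C1), because it ends as the C1 ketone in step 20.

Step 1
Reactants: 1 (S)-glyceraldehyde acetonide; 2 ethyl 2-[bis(2,2,2-trifluoroethoxy)phosphoryl]propanoate
Product: 3 ethyl (2Z)-3-[(4R)-2,2-dimethyl-1,3-dioxolan-4-yl]-2-methylprop-2-enoate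
Conditions: KN(SiMe3)2, 18-crown-6, THF, −78 °C
Reagents that add atoms: none
Why: Still–Gennari olefination, in which the electron-poor bis(trifluoroethyl) phosphonate makes collapse of the kinetic adduct fast and so should give the Z-trisubstituted enoate (ester cis to the dioxolane) without touching the C8 centre of 1.

Step 2
Reactants: 3 Z-enoate
Product: 4 ethyl (2S,3S)-2,3-dihydroxy-3-[(4S)-2,2-dimethyl-1,3-dioxolan-4-yl]-2-methylpropanoate
Conditions: OsO4 (2 mol %), N-methylmorpholine N-oxide, acetone/H2O, rt
Reagents that add atoms: N-methylmorpholine N-oxide (C[N+]1([O-])CCOCC1); water (O)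
Why: catalytic OsO4 dihydroxylation adds both oxygens syn to the Z-alkene from the face anti to the allylic C8–O bond in the conformer fixed by allylic strain (the empirical osmylation rule for allylic ethers, most reliable for Z-alkenes), which should set C9 and C10 in the all-erythro (L-ribo) array of the target.

Step 3
Reactants: 4 diol ester
Product: 5 ethyl (4S,5S)-5-[(4S)-2,2-dimethyl-1,3-dioxolan-4-yl]-2,2,4-trimethyl-1,3-dioxolane-4-carboxylate
Conditions: 2,2-dimethoxypropane, pyridinium p-toluenesulfonate (cat.), CH2Cl2, rt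
Reagents that add atoms: 2,2-dimethoxypropane (COC(C)(C)OC)
Why: acid-catalysed transketalisation ties the secondary and the tertiary hydroxyl into an isopropylidene acetal, which removes acidic protons before the hydride and organolithium steps.

Step 4
Reactants: 5 bis-acetonide ester
Product: 6 (4S,5S)-5-[(4S)-2,2-dimethyl-1,3-dioxolan-4-yl]-2,2,4-trimethyl-1,3-dioxolane-4-carbaldehyde (C1 aldehyde)
Conditions: i-Bu2AlH (1.1 equiv), CH2Cl2, −78 °C; aq. potassium sodium tartrate
Reagents that add atoms: none
Why: low-temperature i-Bu2AlH reduction of an α-alkoxy ester stops at the chelated tetrahedral aluminate, which gives the aldehyde on work-up, and the quaternary α-carbon (C10) cannot epimerise.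

Step 5
Reactants: 6 C1 aldehyde
Product: 7 chlorohydrin, 6 with CHO replaced by CH(OH)CH2Cl (C1 epimers; C8, C9, C10 as in 6)
Conditions: ClCH2I, MeLi·LiBr, THF, −78 °C; AcOH, −78 °C
Reagents that add atoms: chloroiodomethane (ClCI)
Why: chloromethyllithium, generated by iodine–lithium exchange in the presence of the aldehyde (carbenoid addition), adds to the carbonyl group, and the cold acidic quench keeps the lithium alkoxide from closing to the epoxide; the new C1 centre is inconsequential.

Step 6
Reactants: 7 chlorohydrin
Product: 8 C1 tert-butyldimethylsilyl (TBS) ether of 7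
Conditions: TBSOTf, 2,6-lutidine, CH2Cl2, −78 → 0 °C
Reagents that add atoms: tert-butyldimethylsilyl trifluoromethanesulfonate (CC(C)(C)[Si](C)(C)OS(=O)(=O)C(F)(F)F)
Why: silyl triflate silylation of the hindered secondary alcohol gives a TBS ether that should survive all steps up to step 19 and makes C1 inert.

Step 7
Reactants: 8 TBS ether
Product: 9 C7,C8-diol (terminal acetonide of 8 removed; C9/C10 acetonide kept)
Conditions: AcOH/H2O (7:3), rt
Reagents that add atoms: none
Why: the unhindered terminal isopropylidene acetal hydrolyses much faster than the internal trisubstituted one (a standard selective mono-deprotection of bis-acetonides), and the hindered TBS ether is stable to aqueous acetic acid.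

Step 8
Reactants: 9 C7,C8-diol
Product: 10 O7,O8-bis(triethylsilyl) ether of 9
Conditions: Et3SiCl, imidazole, DMF, 0 °C → rt
Reagents that add atoms: chlorotriethylsilane (CC[Si](Cl)(CC)CC)
Why: standard silylation of the primary and the secondary hydroxyl gives the substrate for the selective oxidation in step 9.

Step 9
Reactants: 10 bis(triethylsilyl) ether
Product: 11 C7 aldehyde with C8–OSiEt3 kept
Conditions: (COCl)2, DMSO, CH2Cl2, −78 → −30 °C; Et3N, −78 → 0 °C
Reagents that add atoms: none
Why: under Swern conditions a primary triethylsilyl ether is cleaved and oxidised directly to the aldehyde while a secondary one is left, which unveils C7 as the aldehyde with O8 still protected and without epimerisation at C8 at low temperature.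

Step 10
Reactants: 11 C7 aldehyde
Product: 12 (E)-alkenyl pinacol boronate (C6=C7, boron on C6)
Conditions: Cl2CHBpin, CrCl2, LiI, THF, rt
Reagents that add atoms: 2-(dichloromethyl)-4,4,5,5-tetramethyl-1,3,2-dioxaborolane (ClC(Cl)B1OC(C)(C)C(C)(C)O1)
Why: Takai–Utimoto boron olefination, in which the geminal dichromium reagent adds to the aldehyde and eliminates to the E-alkenylboronate; divalent chromium in THF is chemoselective for the aldehyde and leaves the alkyl chloride, acetal and silyl ethers alone.

Step 11
Reactants: 13 propargyl alcohol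
Product: 15 (Z)-3-iodo-2-methylprop-2-en-1-ol, via alkenylmagnesium alkoxide 14 (not isolated)
Conditions: MeMgBr (2.5 equiv), CuI (10 mol %), THF, −10 °C → rt; then I2, −78 → 0 °C
Reagents that add atoms: methylmagnesium bromide (C[Mg]Br); iodine (II)
Why: copper-catalysed anti-carbomagnesiation of the magnesium alkoxide of propargyl alcohol places the methyl group on the internal carbon and magnesium cis to the CH2O group in a five-membered chelate, and iodinolysis with retention gives the Z-iodide.

Step 12
Reactants: 15 (Z)-iodo alcohol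
Product: 16 tert-butyl{[(2Z)-3-iodo-2-methylprop-2-en-1-yl]oxy}diphenylsilane (TBDPS ether)
Conditions: TBDPSCl, imidazole, CH2Cl2, rt
Reagents that add atoms: tert-butyl(chloro)diphenylsilane (CC(C)(C)[Si](Cl)(c1ccccc1)c1ccccc1)
Why: standard silylation; the TBDPS ether is chosen because it should survive the acidic steps 15 and 17.

Step 13
Reactants: 12 (E)-alkenyl boronate; 16 (Z)-alkenyl iodide
Product: 17 (4Z,6E)-diene (C3–OTBDPS; C8–OSiEt3; C9/C10 acetonide; C1–OTBS; C2–Cl)
Conditions: PdCl2(dppf) (5 mol %), aq. K3PO4, THF, 45 °C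
Reagents that add atoms: none
Why: Suzuki–Miyaura coupling of an alkenylboronate with an alkenyl iodide proceeds with retention at both partners and should give the (4Z,6E)-diene, the mild phosphate base sparing the silyl ethers and the alkyl chloride.

Step 14
Reactants: 17 (4Z,6E)-diene; 18 2-bromoacrylic acid
Product: 20 trans-α-methylene-γ-butyrolactone (C6 R; C7 S; 4Z kept; other groups as in 17), via oxa-palladacycle 19 (not isolated)
Conditions: Pd(OAc)2 (10 mol %), tri(2-furyl)phosphine (20 mol %), Ag2CO3 (1.5 equiv), DMF, 65 °C, slow addition of 18 (2.5 equiv)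
Reagents that add atoms: none
Why: Proposed new method: oxidative addition of zerovalent palladium into the C–Br bond of 18 gives an α-carboxyvinylpalladium species that inserts the less substituted C6=C7 alkene of 17 with the vinyl carbon going to C7, so that palladium ends as a C4–C5–C6 π-allyl held in the six-membered oxa-palladacycle 19, and C–O reductive elimination at C6 then closes the lactone; the closest known reaction type is the Larock heteroannulation of 1,3-dienes by o-iodobenzoic acids and by vinylic halides that carry an O–H or N–H group. The lactone closes in a 5-exo sense at the proximal allyl terminus C6, since attack at C4 would need a seven-membered ring. C7 is set by 1,2-induction from C8: the vinylpalladium is expected to add anti to the C8–C9 bond with the C8–OSiEt3 group inside (inside-alkoxy model), which puts C11 and O8 in the erythro relation of the target. C6 is set by delivery of the carboxylate oxygen from the palladium-bearing face (net syn addition of C11 and O across the E-alkene, favoured by the halide-free conditions created by Ag2CO3), which gives the trans-lactone; because zerovalent palladium can re-ionise the allylic lactone, the more stable trans isomer is also the thermodynamic one. The Z geometry of C4=C5 is kept because the allyl terminus C4 is tertiary and does not undergo syn–anti exchange. The step needs site selectivity for C7 over C4 (secured by the lower substitution of C6=C7), lactonisation faster than β-hydride elimination (secured by the intramolecular carboxylate), and tolerance of the silyl ethers, the acetonide and the alkyl chloride (secured by the weakly basic conditions).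

Step 15
Reactants: 20 lactone
Product: 21 C8 alcohol (triethylsilyl group removed)
Conditions: pyridinium p-toluenesulfonate, MeOH/CH2Cl2, 0 °C
Reagents that add atoms: none
Why: mild acid-catalysed methanolysis removes the secondary triethylsilyl ether far faster than the hindered TBS ether, the TBDPS ether or the internal acetonide.

Step 16
Reactants: 21 C8 alcohol; 22 angelic acid
Product: 24 C8 angelate, via mixed anhydride 23 (not isolated)
Conditions: 2,4,6-trichlorobenzoyl chloride, Et3N, toluene, rt; then 21, 80 °C
Reagents that add atoms: none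
Why: Yamaguchi-type esterification through the 2,4,6-trichlorobenzoyl mixed anhydride is the established way to angeloylate hindered secondary alcohols without Z-to-E isomerisation to the tiglate, and with C1 masked there is no hemiketal to compete for O8.

Step 17
Reactants: 24 C8 angelate
Product: 25 C9,C10-diol (acetonide removed)
Conditions: CF3CO2H/H2O (9:1), CH2Cl2, 0 °C
Reagents that add atoms: none
Why: brief treatment with aqueous trifluoroacetic acid hydrolyses the remaining isopropylidene acetal while the esters, the lactone, the hindered TBS ether and the TBDPS ether should persist.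

Step 18
Reactants: 25 C9,C10-diol
Product: 26 C9 acetate (C10–OH free)
Conditions: Ac2O, pyridine, DMAP (cat.), CH2Cl2, 0 °C → rt
Reagents that add atoms: acetic anhydride (CC(=O)OC(C)=O)
Why: acetylation is selective for the secondary C9 hydroxyl because the C10 hydroxyl is tertiary, and fast acetylation leaves little time for migration of the neighbouring angelate.

Step 19
Reactants: 26 C9 acetate
Product: 27 C1,C3-diol (both silyl ethers removed)
Conditions: HF·pyridine, pyridine, THF, 0 °C → rt
Reagents that add atoms: none
Why: buffered HF·pyridine cleaves both silyl ethers under non-basic conditions that should not cause acyl migration, lactone opening or epoxide formation from the chlorohydrin.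

Step 20
Reactants: 27 C1,C3-diol
Product: 28 α-chloro ketone (Z)-enal
Conditions: Dess–Martin periodinane, NaHCO3, CH2Cl2, 0 °C → rt
Reagents that add atoms: none
Why: Dess–Martin oxidation turns the chlorohydrin into the α-chloro ketone and the Z-allylic alcohol into the Z-enal in one operation, under buffered conditions that should not isomerise the enal, the tertiary hydroxyl being inert.

Step 21
Reactants: 28 α-chloro ketone (Z)-enal
Product: 30 CNP0308559.3 (target), via samarium enolate 29 (not isolated)
Conditions: SmI2 (2.5 equiv), THF, −78 °C, slow addition of 28 at high dilution; aq. NH4Cl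
Reagents that add atoms: none
Why: SmI2 reduces the α-chloro ketone at −78 °C to the trivalent samarium enolate 29, which adds to the enal intramolecularly (Reformatsky-type aldol ring closure, precedented for medium rings) before the enal, the unsaturated esters or the lactone are reduced; C3 is set in a chelated chair-like transition state in which the s-trans Z-enal is attacked on its outer face, expected to give the 3R alcohol.

**Compound list**
1 | (S)-glyceraldehyde acetonide, (4S)-2,2-dimethyl-1,3-dioxolane-4-carbaldehyde | O=C[C@H]1OC(C)(C)OC1 | starting material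
2 | ethyl 2-[bis(2,2,2-trifluoroethoxy)phosphoryl]propanoate | CCOC(=O)C(C)P(=O)(OCC(F)(F)F)OCC(F)(F)F | starting material
3 | ethyl (2Z)-3-[(4R)-2,2-dimethyl-1,3-dioxolan-4-yl]-2-methylprop-2-enoate | CCOC(=O)/C(C)=C\[C@H]1OC(C)(C)OC1 | intermediate
4 | ethyl (2S,3S)-2,3-dihydroxy-3-[(4S)-2,2-dimethyl-1,3-dioxolan-4-yl]-2-methylpropanoate | CCOC(=O)[C@@](C)(O)[C@@H](O)[C@H]1OC(C)(C)OC1 | intermediate
5 | ethyl (4S,5S)-5-[(4S)-2,2-dimethyl-1,3-dioxolan-4-yl]-2,2,4-trimethyl-1,3-dioxolane-4-carboxylate | CCOC(=O)[C@@]1(C)OC(C)(C)O[C@H]1[C@H]2OC(C)(C)OC2 | intermediate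
6 | (4S,5S)-5-[(4S)-2,2-dimethyl-1,3-dioxolan-4-yl]-2,2,4-trimethyl-1,3-dioxolane-4-carbaldehyde | O=C[C@@]1(C)OC(C)(C)O[C@H]1[C@H]2OC(C)(C)OC2 | intermediate
7 | chlorohydrin: 6 with CHO replaced by CH(OH)CH2Cl (C1 epimers) | ClCC(O)[C@@]1(C)OC(C)(C)O[C@H]1[C@H]2OC(C)(C)OC2 | intermediate
8 | C1 TBS ether of 7 | ClCC(O[Si](C)(C)C(C)(C)C)[C@@]1(C)OC(C)(C)O[C@H]1[C@H]2OC(C)(C)OC2 | intermediate
9 | C7,C8-diol (C9/C10 acetonide, C1–OTBS, C2–Cl) | ClCC(O[Si](C)(C)C(C)(C)C)[C@@]1(C)OC(C)(C)O[C@H]1[C@@H](O)CO | intermediate
10 | O7,O8-bis(triethylsilyl) ether of 9 | ClCC(O[Si](C)(C)C(C)(C)C)[C@@]1(C)OC(C)(C)O[C@H]1[C@@H](O[Si](CC)(CC)CC)CO[Si](CC)(CC)CC | intermediate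
11 | C7 aldehyde with C8–OSiEt3 | ClCC(O[Si](C)(C)C(C)(C)C)[C@@]1(C)OC(C)(C)O[C@H]1[C@@H](O[Si](CC)(CC)CC)C=O | intermediate
12 | (E)-C6=C7 alkenyl pinacol boronate | ClCC(O[Si](C)(C)C(C)(C)C)[C@@]1(C)OC(C)(C)O[C@H]1[C@@H](O[Si](CC)(CC)CC)/C=C/B2OC(C)(C)C(C)(C)O2 | intermediate
13 | propargyl alcohol (prop-2-yn-1-ol) | C#CCO | starting material
14 | (Z)-alkenylmagnesium alkoxide from 13 (Mg cis to CH2O) | Br[Mg]/C=C(/C)CO[Mg]Br | intermediate
15 | (Z)-3-iodo-2-methylprop-2-en-1-ol | I/C=C(/C)CO | intermediate
16 | tert-butyl{[(2Z)-3-iodo-2-methylprop-2-en-1-yl]oxy}diphenylsilane | I/C=C(/C)CO[Si](c1ccccc1)(c1ccccc1)C(C)(C)C | intermediate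
17 | (4Z,6E)-diene (C3–OTBDPS, C8–OSiEt3, C9/C10 acetonide, C1–OTBS, C2–Cl) | ClCC(O[Si](C)(C)C(C)(C)C)[C@@]1(C)OC(C)(C)O[C@H]1[C@@H](O[Si](CC)(CC)CC)/C=C/C=C(/C)CO[Si](c2ccccc2)(c2ccccc2)C(C)(C)C | intermediate
18 | 2-bromoacrylic acid (2-bromoprop-2-enoic acid) | C=C(Br)C(=O)O | starting material
19 | oxa-palladacycle (allylpalladium carboxylate drawn in its σ-allyl form, ligands omitted, C6 undefined) | ClCC(O[Si](C)(C)C(C)(C)C)[C@@]1(C)OC(C)(C)O[C@H]1[C@@H](O[Si](CC)(CC)CC)[C@H]2C(=C)C(=O)O[Pd]C2/C=C(/C)CO[Si](c3ccccc3)(c3ccccc3)C(C)(C)C | intermediate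
20 | trans-α-methylene-γ-butyrolactone (6R,7S; C8–OSiEt3) | ClCC(O[Si](C)(C)C(C)(C)C)[C@@]1(C)OC(C)(C)O[C@H]1[C@@H](O[Si](CC)(CC)CC)[C@@H]2[C@@H](/C=C(/C)CO[Si](c3ccccc3)(c3ccccc3)C(C)(C)C)OC(=O)C2=C | intermediate
21 | C8 alcohol | ClCC(O[Si](C)(C)C(C)(C)C)[C@@]1(C)OC(C)(C)O[C@H]1[C@@H](O)[C@@H]2[C@@H](/C=C(/C)CO[Si](c3ccccc3)(c3ccccc3)C(C)(C)C)OC(=O)C2=C | intermediate
22 | angelic acid, (2Z)-2-methylbut-2-enoic acid | C/C=C(/C)C(=O)O | starting material
23 | angelic 2,4,6-trichlorobenzoic mixed anhydride | C/C=C(/C)C(=O)OC(=O)c1c(Cl)cc(Cl)cc1Cl | intermediate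
24 | C8 angelate (C9/C10 acetonide) | ClCC(O[Si](C)(C)C(C)(C)C)[C@@]1(C)OC(C)(C)O[C@H]1[C@@H](OC(=O)/C(C)=C\C)[C@@H]2[C@@H](/C=C(/C)CO[Si](c3ccccc3)(c3ccccc3)C(C)(C)C)OC(=O)C2=C | intermediate
25 | C9,C10-diol with C8 angelate | ClCC(O[Si](C)(C)C(C)(C)C)[C@@](C)(O)[C@@H](O)[C@@H](OC(=O)/C(C)=C\C)[C@@H]1[C@@H](/C=C(/C)CO[Si](c2ccccc2)(c2ccccc2)C(C)(C)C)OC(=O)C1=C | intermediate
26 | C9 acetate, C8 angelate, C10–OH | ClCC(O[Si](C)(C)C(C)(C)C)[C@@](C)(O)[C@@H](OC(C)=O)[C@@H](OC(=O)/C(C)=C\C)[C@@H]1[C@@H](/C=C(/C)CO[Si](c2ccccc2)(c2ccccc2)C(C)(C)C)OC(=O)C1=C | intermediate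
27 | C1,C3-diol (chlorohydrin and Z-allylic alcohol) | ClCC(O)[C@@](C)(O)[C@@H](OC(C)=O)[C@@H](OC(=O)/C(C)=C\C)[C@@H]1[C@@H](/C=C(/C)CO)OC(=O)C1=C | intermediate
28 | α-chloro ketone (Z)-enal | ClCC(=O)[C@@](C)(O)[C@@H](OC(C)=O)[C@@H](OC(=O)/C(C)=C\C)[C@@H]1[C@@H](/C=C(/C)C=O)OC(=O)C1=C | intermediate
29 | samarium enolate of the C1 ketone | C=C(O[Sm](I)I)[C@@](C)(O)[C@@H](OC(C)=O)[C@@H](OC(=O)/C(C)=C\C)[C@@H]1[C@@H](/C=C(/C)C=O)OC(=O)C1=C | intermediate
30 | CNP0308559.3, (3R,4Z,6R,7S,8S,9S,10S)-9-acetoxy-8-angeloyloxy-3,10-dihydroxy-1-oxogermacra-4,11(13)-dien-12,6-olide | C=C1C(=O)O[C@@H]2/C=C(/C)[C@H](O)CC(=O)[C@@](C)(O)[C@@H](OC(C)=O)[C@@H](OC(=O)/C(C)=C\C)[C@@H]12 | target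

**Total step count:** 21. **Longest linear sequence:** 19 (steps 1–10 and 13–21).

**Steps most likely to fail**

Step 14 (proposed new method). The carbopalladation may show poor facial selectivity at C7. The π-allyl may lose a β-hydride to give trienes instead of closing at oxygen. Outer-sphere attack of the carboxylate would give the cis-lactone.

Step 21. The enal may be reduced or pinacol-coupled by SmI2, the chain may oligomerise instead of closing the ten-membered ring, and the facial selectivity at C3 may be low. Fallback, setting out from 28 and coming back at 30: the chlorine is removed with Zn in acetic acid to give the methyl ketone F1. This is enolised with dicyclohexylboron chloride and triethylamine at −78 °C to the boron enolate F2. Intramolecular boron aldol addition through a tight closed transition state and non-oxidative work-up give 30. This route is non-reducing and has a facial preference independent of the samarium chelate.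

Step 16. Acylation of the hindered C8 hydroxyl may be slow, the angeloyl group may isomerise to tigloyl, and base at 80 °C may move the lactone from O6 to O8 so that O6 is acylated instead. Fallback, setting out from 21 and phosphonate 2 and coming back at 24: acidic hydrolysis of 2 (aq. HCl, dioxane) gives the phosphonopropanoic acid F3. Carbodiimide coupling of F3 with 21 at 0 °C gives the phosphonate ester F4. A Still–Gennari olefination of F4 with acetaldehyde (K2CO3, 18-crown-6, toluene, −20 °C) builds the Z-alkene on the ester and gives 24. The Z geometry then comes from the olefination and not from transfer of a preformed angeloyl group.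

**Further compounds**
F1 | step 21 | methyl ketone (Z)-enal (28 without chlorine) | CC(=O)[C@@](C)(O)[C@@H](OC(C)=O)[C@@H](OC(=O)/C(C)=C\C)[C@@H]1[C@@H](/C=C(/C)C=O)OC(=O)C1=C
F2 | step 21 | dicyclohexylboron enolate of F1 | C=C(OB(C1CCCCC1)C1CCCCC1)[C@@](C)(O)[C@@H](OC(C)=O)[C@@H](OC(=O)/C(C)=C\C)[C@@H]1[C@@H](/C=C(/C)C=O)OC(=O)C1=C
F3 | step 16 | 2-[bis(2,2,2-trifluoroethoxy)phosphoryl]propanoic acid | CC(C(=O)O)P(=O)(OCC(F)(F)F)OCC(F)(F)F
F4 | step 16 | C8 2-[bis(2,2,2-trifluoroethoxy)phosphoryl]propanoate of 21 | ClCC(O[Si](C)(C)C(C)(C)C)[C@@]1(C)OC(C)(C)O[C@H]1[C@@H](OC(=O)C(C)P(=O)(OCC(F)(F)F)OCC(F)(F)F)[C@@H]2[C@@H](/C=C(/C)CO[Si](c3ccccc3)(c3ccccc3)C(C)(C)C)OC(=O)C2=C
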